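- larch: substrate 0.40 M; coupling partner 1.6 M; free catalyst 20 mM; the very flask that is asked about, followed so far
- flask: substrate 0.40 M; coupling partner 1.60 M; free catalyst 20 mM

larch run (percent of the substrate charged)

| time / h | product / % | substrate / % |
|---|---|---|
| 0.250 | 9 | 89 |
| 0.833 | 27 | 71 |
| 1.33 | 47 | 53 |
| 2.00 | 61 | 33 |
| 3.00 | 87 | 13 |
| 4.00 | 94 | 4 |

(standard deviation of a reading: 2 percentage points)

* factor on the rate of making product when 30% of the substrate are converted if free catalyst is charged twice over
* factor on the rate when 30% of the substrate are converted if free catalyst is charged at 4.0 mM instead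

- the numbers in the tables scatter with a standard deviation of 2 percentage points
- steps that have been proposed: free catalyst -> spent catalyst; coupling partner + free catalyst <-> catalyst intermediate A; 2 catalyst intermediate B <-> resting dimer; catalyst intermediate C -> free catalyst + product; substrate + catalyst intermediate B -> catalyst intermediate C; catalyst intermediate A -> catalyst intermediate B
- no earlier run changes the charge of free catalyst; that part of a forecast is a guess

1. I start from amounts: the substrate charged is 20.0 times the free catalyst charged, so each catalyst has that many turnovers to make in this flask.

2. The larch run is this same flask, followed so far. Around 30% conversion its substrate falls from 89% to 53% of the charge between 0.250 h and 1.33 h, so I read a fall of 0.333 h⁻¹ as a fraction of the charge, scatter included.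

3. Multiplied by the turnovers owed, that gives 6.67 h⁻¹. I carry this as the turnover frequency: turnovers per hour for each catalyst charged, at 30% conversion.

4. The first setting is a doubled catalyst charge. If the turnover frequency holds, the rate is multiplied by 2.

5. The second setting is a catalyst charge of 4.0 mM. If the turnover frequency holds, the factor is 0.200. Both are my own guesses; no earlier run changes this charge.

6. The forecast gives 1.7 (1.4 to 2) and 0.26 (0.18 to 0.42), on the ground that “turnover is partly limited by the step before substrate entry, which is first order in catalyst”. Its factors differ from mine: lower on doubling and higher at the small charge.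

7. The flask gives 1.90 on doubling and 0.214 at 4.0 mM.

    free catalyst → spent catalyst (k = 9.70 × 10⁻⁸ s⁻¹)
    coupling partner + free catalyst ⇌ catalyst intermediate A (K = 1.20 M⁻¹, k = 0.00900 M⁻¹ s⁻¹)
    2 catalyst intermediate B ⇌ resting dimer (K = 60.0 M⁻¹, k = 0.0740 M⁻¹ s⁻¹)
    catalyst intermediate C → free catalyst + product (k = 0.00560 s⁻¹)
    substrate + catalyst intermediate B → catalyst intermediate C (k = 0.0350 M⁻¹ s⁻¹)
    catalyst intermediate A → catalyst intermediate B (k = 0.0150 s⁻¹)

Carried on from 6.67 h⁻¹, these factors give a turnover frequency of 6.33 h⁻¹ in the flask with the doubled charge and 7.13 h⁻¹ in the flask at 4.0 mM. Catalyst intermediate C releases product at 20.2 h⁻¹, while catalyst intermediate A moves on at 54.0 h⁻¹ and catalyst intermediate B reacts at 50 h⁻¹ with substrate as charged, so the release of product is slower than both. In this flask at 1.00 h, catalyst intermediate C is the resting state, ahead of every other form, with 33.9% of the catalyst.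

Readings and results stem from a simulated flask on assumed constants, noise included.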